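A direct plan would keep ring A from phloroglucinol A1 and build ring C on it. The bis-MOM dihydrocoumarin A2 would be opened with a methyl Grignard reagent and ortho-formylated to salicylaldehyde A3, O-vinylated with a 1-phenylvinylboron reagent to aryl enol ether A4, and closed by an enantioselective rhodium hydroacylation to flavanone A5. Acid would then strip the MOM groups to give the 5,7-dihydroxyflavanone A6, and a Mitsunobu reaction would methylate O7.
Its weakest points would be:
- The hydroacylation that closes ring C and sets C2 at once: an aryl enol ether has not served as the alkene, the acyl rhodium hydride can lose CO or close 5-exo, and the enantioselectivity is unknown, all on the most advanced material.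
- The copper-mediated O-vinylation of a phenol that is flanked by a formyl group and an alkyl chain and held in a chelate, which must deliver an acid-labile enol ether.
- The protecting-group detour: two MOM ethers put on, removed in acid beside a tertiary alcohol and a freed 7-OH (dimethylchroman formation, dehydration), then a selective 7-O-methylation, so three steps to place one methyl group.

**Plan of the new route**
Ring C is made first and ring A last. The retrosynthesis cuts the tertiary C–OH (hydration of a prenyl group), then ring A at C5–C6, C7–C8 and C4a–C5, giving a vinylketene centred on C8 plus methoxyacetylene.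
Ring C goes back to a δ-hydroxy-β-diketone (O1–C8a, then C4–C4a), and C2 is bought as ethyl (S)-3-hydroxy-3-phenylpropanoate.
The enabling feature is the 1,3,5-oxygen pattern of ring A laid over the enol-ether bond C4a=C8a of ring C: C5–OH is a ketene carbonyl, C7–OMe the oxygenated carbon of an ynol ether, and O1–C8a the vinylogous ester of a 2,3-dihydro-4H-pyran-4-one.
C2 is never formed in a ring closure and its C–O bond is never broken. No phenol is protected or vinylated, because O5 arrives free and O7 arrives methylated. The tertiary alcohol appears last, under neutral conditions, on a ring with no free ortho-phenol.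

Key step: step 6

Remark: atom labels C2 to C8a refer to the flavanone numbering of the target throughout. The carbon that becomes aromatic C8 is a labile stereocentre in every intermediate from the alkylated acetoacetate to the ketene, so those compounds are carried as epimer mixtures. Methoxyacetylene is volatile and seldom stocked, so its preparation is included.

Step 1
Reactants: 1 allyl acetoacetate; 2 prenyl bromide (1-bromo-3-methylbut-2-ene)
Product: 3 allyl 2-acetyl-5-methylhex-4-enoate
Conditions: 1 (1.3 equiv), K2CO3 (1.5 equiv), acetone, reflux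
Reagents that add atoms: none
Why: Acetoacetic ester C-alkylation: the potassium enolate of 1 displaces the allylic bromide by SN2 and the excess of 1 keeps dialkylation low; the allyl ester is chosen because it can later be removed without acid or hydroxide.

Step 2
Reactants: 4 ethyl (3S)-3-hydroxy-3-phenylpropanoate
Product: 5 (3S)-3-hydroxy-N-methoxy-N-methyl-3-phenylpropanamide
Conditions: MeNH(OMe)·HCl (2.5 equiv), i-PrMgCl (6.0 equiv), THF, −20 → 0 °C
Reagents that add atoms: N,O-dimethylhydroxylamine hydrochloride, CNOC.Cl
Why: Weinreb amide formation by aminolysis of the ester with the chloromagnesium amide tolerates the free β-hydroxyl as its magnesium alkoxide and leaves the benzylic stereocentre, the future C2, untouched.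

Step 3
Reactants: 3 allyl 2-acetyl-5-methylhex-4-enoate; 5 (3S)-3-hydroxy-N-methoxy-N-methyl-3-phenylpropanamide
Product: 8 allyl 5-methyl-2-[(2S)-4-oxo-2-phenyl-3,4-dihydro-2H-pyran-6-yl]hex-4-enoate, via hydroxy diketo ester 6 (not isolated), via hemiketal 7 (not isolated)
Conditions: 3 (3.0 equiv), LiN(i-Pr)2 (LDA, 6.1 equiv), THF, −78 → 0 °C (20 min); 5 (1.0 equiv), −78 → −20 °C; AcOH quench; crude 6, TsOH·H2O (0.1 equiv), CH2Cl2, 20 °C
Reagents that add atoms: none
Why: γ-Acylation of the β-keto ester dianion of 3 by the Weinreb amide (crossed Claisen condensation, one equivalent of dianion being spent on the hydroxyl and the chelated tetrahedral intermediate preventing over-addition) forms C4–C4a, and 6 then closes ring C by acid-catalysed hemiketalisation at C8a (6-exo-trig) and dehydration to the vinylogous ester, the C2–O bond of 5 never being broken, while holding the dianion at or below 0 °C keeps the dianionic Carroll rearrangement of the allyl ester from setting in.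

Step 4
Reactants: 8 allyl 5-methyl-2-[(2S)-4-oxo-2-phenyl-3,4-dihydro-2H-pyran-6-yl]hex-4-enoate
Product: 9 5-methyl-2-[(2S)-4-oxo-2-phenyl-3,4-dihydro-2H-pyran-6-yl]hex-4-enoic acid
Conditions: Pd(PPh3)4 (3 mol %), sodium p-toluenesulfinate (1.2 equiv), THF/MeOH, 0 → 20 °C; cold 0.5 M HCl to pH 3; used at once
Reagents that add atoms: none
Why: Tsuji–Trost deallylation: zerovalent palladium ionises the allyl ester and the non-basic sulfinate captures the π-allyl unit, so the acid is freed without hydroxide (which would open the vinylogous ester) and without strong acid (which would attack the prenyl group).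

Step 5
Reactants: 10 chloroacetaldehyde dimethyl acetal
Product: 13 methoxyacetylene, via 1-chloro-2-methoxyethene 11 (not isolated), via sodium methoxyacetylide 12 (not isolated)
Conditions: NaNH2 (3.1 equiv), liquid NH3, −33 °C; NH3 evaporated; sat. aq. NH4Cl, −20 °C; distilled (bp 23 °C) into cold toluene and kept as a solution
Reagents that add atoms: none
Why: Base-induced double elimination of a chloroacetal (loss of MeOH, then of HCl) is the standard preparation of alkoxyacetylenes, the third equivalent of amide holding the product as its sodium acetylide until the quench.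

Step 6
Reactants: 9 5-methyl-2-[(2S)-4-oxo-2-phenyl-3,4-dihydro-2H-pyran-6-yl]hex-4-enoic acid; 13 methoxyacetylene
Product: 19 (2S)-5-hydroxy-7-methoxy-8-(3-methylbut-2-en-1-yl)-2-phenylchroman-4-one, via acid chloride 14 (not isolated), via vinylketene 15 (not isolated), via 4-vinylcyclobutenone 16 (not isolated), via dienylketene 17 (not isolated), via cyclohexadienone 18 (not isolated)
Conditions: 1-chloro-N,N,2-trimethylprop-1-en-1-amine (1.1 equiv), CH2Cl2, 0 °C; solvent exchange to toluene; 13 (5 equiv), i-Pr2NEt (1.05 equiv, added over 2 h), −20 → 20 °C; filtration under argon, excess 13 removed in an argon stream; toluene, 85 °C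
Reagents that add atoms: none
Why: Proposed new method: the neutral chloroenamine converts 9 into acid chloride 14, whose C8–H is acidified by the acyl chloride and by the vinylogous ester of ring C and is removed by the amine to give vinylketene 15; the nucleophilic CH terminus of 13 adds to the ketene carbonyl carbon in a [2+2] cycloaddition (C5–C6 and C7–C8) to give cyclobutenone 16, which at 85 °C opens by conrotatory 4π cleavage of C5–C8 to dienylketene 17 and closes to dienone 18, whose C4a–H lies between two carbonyls and tautomerises at once to the phenol. The closest known reaction type is the Danheiser benzannulation of cyclobutenone- or diazo-ketone-derived vinylketenes with alkoxy- and siloxyacetylenes, together with the [2+2] addition of acid-chloride-derived ketenes to alkoxyacetylenes; what has not been shown is a vinylketene made by dehydrochlorination whose vinyl unit is the enol-ether double bond of a dihydropyranone. Ring A closes by disrotatory 6π electrocyclisation (C4a–C5) onto C4a, the only free terminus of the triene, and release of four-ring strain plus aromatisation drive the cascade, leaving O5 as a free hydroxyl hydrogen-bonded to C4=O and the methoxy group on C7. No new stereocentre remains, since C8 in 16 and C4a in 18 are transient, and C2 is not touched because, before heating, the amine is filtered off as its hydrochloride and the excess of 13 is stripped so that phenol 19 cannot add to it. The step needs [2+2] addition to outrun ketene dimerisation and needs the regiochemistry that puts OMe on C7 next to C8: excess 13 with slow addition of base should secure the first and the polarity of the ynol ether (β-carbon nucleophilic) the second. A ring opening that turns the pyranonyl group outward is harmless because 16 and 17 interconvert.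

Step 7
Reactants: 19 (2S)-5-hydroxy-7-methoxy-8-(3-methylbut-2-en-1-yl)-2-phenylchroman-4-one
Product: 20 (2S)-5-hydroxy-8-(3-hydroxy-3-methylbutyl)-7-methoxy-2-phenylchroman-4-one (target)
Conditions: Co(acac)2 (20 mol %), PhSiH3 (2.5 equiv), O2 (1 atm), THF, 20 °C; aq. Na2S2O3
Reagents that add atoms: dioxygen, O=O
Why: Mukaiyama hydration: hydrogen-atom transfer from a cobalt hydride to the trisubstituted alkene gives the tertiary radical, which is trapped by O2 and reduced to the tertiary alcohol (Markovnikov), under neutral conditions that should leave C4=O, the chelated phenol and the base-labile C2 centre untouched, and with O7 already methylated no chroman can form.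

**Compound list**
1 | allyl acetoacetate (prop-2-en-1-yl 3-oxobutanoate) | CC(=O)CC(=O)OCC=C | starting material
2 | prenyl bromide (1-bromo-3-methylbut-2-ene) | CC(C)=CCBr | starting material
3 | allyl 2-acetyl-5-methylhex-4-enoate (racemic) | CC(=O)C(CC=C(C)C)C(=O)OCC=C | intermediate
4 | ethyl (3S)-3-hydroxy-3-phenylpropanoate | O[C@H](c1ccccc1)CC(=O)OCC | starting material
5 | (3S)-3-hydroxy-N-methoxy-N-methyl-3-phenylpropanamide | O[C@H](c1ccccc1)CC(=O)N(C)OC | intermediate
6 | allyl (7S)-7-hydroxy-2-(3-methylbut-2-en-1-yl)-3,5-dioxo-7-phenylheptanoate (epimers at C2 of the chain) | O[C@H](c1ccccc1)CC(=O)CC(=O)C(CC=C(C)C)C(=O)OCC=C | intermediate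
7 | allyl 2-[(6S)-2-hydroxy-4-oxo-6-phenyloxan-2-yl]-5-methylhex-4-enoate (hemiketal, isomer mixture) | O1[C@H](c2ccccc2)CC(=O)CC1(O)C(CC=C(C)C)C(=O)OCC=C | intermediate
8 | allyl 5-methyl-2-[(2S)-4-oxo-2-phenyl-3,4-dihydro-2H-pyran-6-yl]hex-4-enoate (epimers at the α-carbon) | O1[C@H](c2ccccc2)CC(=O)C=C1C(CC=C(C)C)C(=O)OCC=C | intermediate
9 | 5-methyl-2-[(2S)-4-oxo-2-phenyl-3,4-dihydro-2H-pyran-6-yl]hex-4-enoic acid (epimers at the α-carbon) | O1[C@H](c2ccccc2)CC(=O)C=C1C(CC=C(C)C)C(=O)O | intermediate
10 | chloroacetaldehyde dimethyl acetal (2-chloro-1,1-dimethoxyethane) | COC(CCl)OC | starting material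
11 | 1-chloro-2-methoxyethene | COC=CCl | intermediate
12 | sodium methoxyacetylide | COC#[C-].[Na+] | intermediate
13 | methoxyacetylene (methoxyethyne) | COC#C | intermediate
14 | 5-methyl-2-[(2S)-4-oxo-2-phenyl-3,4-dihydro-2H-pyran-6-yl]hex-4-enoyl chloride | O1[C@H](c2ccccc2)CC(=O)C=C1C(CC=C(C)C)C(Cl)=O | intermediate
15 | (2S)-6-(5-methyl-1-oxohexa-1,4-dien-2-yl)-2-phenyl-2,3-dihydro-4H-pyran-4-one (vinylketene) | O1[C@H](c2ccccc2)CC(=O)C=C1C(CC=C(C)C)=C=O | intermediate
16 | (2S)-6-[2-methoxy-1-(3-methylbut-2-en-1-yl)-4-oxocyclobut-2-en-1-yl]-2-phenyl-2,3-dihydro-4H-pyran-4-one (epimers at the ring carbon) | O1[C@H](c2ccccc2)CC(=O)C=C1C3(CC=C(C)C)C(=O)C=C3OC | intermediate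
17 | (2S)-6-(3-methoxy-7-methyl-1-oxoocta-1,3,6-trien-4-yl)-2-phenyl-2,3-dihydro-4H-pyran-4-one (dienylketene) | O1[C@H](c2ccccc2)CC(=O)C=C1C(CC=C(C)C)=C(OC)C=C=O | intermediate
18 | (2S)-7-methoxy-8-(3-methylbut-2-en-1-yl)-2-phenyl-2,3-dihydro-4H-chromene-4,5(4aH)-dione | O1[C@H](c2ccccc2)CC(=O)C3C1=C(CC=C(C)C)C(OC)=CC3=O | intermediate
19 | (2S)-5-hydroxy-7-methoxy-8-(3-methylbut-2-en-1-yl)-2-phenylchroman-4-one | COc1cc(O)c2c(c1CC=C(C)C)O[C@H](c1ccccc1)CC2=O | intermediate
20 | (2S)-5-hydroxy-8-(3-hydroxy-3-methylbutyl)-7-methoxy-2-phenylchroman-4-one | COc1cc(O)c2c(c1CCC(C)(C)O)O[C@H](c1ccccc1)CC2=O | target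

**Step count and risks**
Total steps: 7. Longest linear sequence: 5 steps (step 1 or 2, then 3, 4, 6, 7).

Steps most likely to fail:

Step 6 (Proposed new method). Dimerisation of the ketene or oligomerisation of the ynol ether may outrun the [2+2] addition, or ketene intermediates may be trapped by the product phenol. The fallback is an ionic Claisen closure of ring A using known chemistry. It sets out from 9.
- Condensation with Meldrum's acid (DCC, DMAP, CH2Cl2, 0 °C) would give 5-{5-methyl-2-[(2S)-4-oxo-2-phenyl-3,4-dihydro-2H-pyran-6-yl]hex-4-enoyl}-2,2-dimethyl-1,3-dioxane-4,6-dione F1.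
- Methanolysis (MeOH, toluene, 70 °C) would give the β-keto ester methyl 7-methyl-3-oxo-4-[(2S)-4-oxo-2-phenyl-3,4-dihydro-2H-pyran-6-yl]oct-6-enoate F2.
- HC(OMe)3 with catalytic TsOH in MeOH would give the enol ether methyl 3-methoxy-7-methyl-4-[(2S)-4-oxo-2-phenyl-3,4-dihydro-2H-pyran-6-yl]octa-2,6-dienoate F3. Here the former carboxyl carbon of 9 is C7 with its methoxy group and the two new carbons are C6 and C5.
- NaOMe (1.1 equiv, THF/MeOH, 0 °C, short contact, AcOH quench) would remove C8–H and close ring A by Claisen attack of C4a on the ester carbon C5, through dienone 18, rejoining the route at 19.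

This is the Claisen-type folding by which tricarbonyl chains give acylphloroglucinols. Its cost is a brief exposure of the flavanone to base.

Step 4. The vinylogous β-keto acid may lose CO2 on palladium or during isolation, or the π-allyl complex may C-allylate the acidic α-carbon. The fallback avoids both the free acid and palladium. It sets out from 5 (with 2).
- tert-Butyl acetoacetate F4 would be alkylated with 2 as in step 1 to tert-butyl 2-acetyl-5-methylhex-4-enoate F5.
- Dianion acylation with 5 and cyclodehydration as in step 3 would pass through tert-butyl (7S)-7-hydroxy-2-(3-methylbut-2-en-1-yl)-3,5-dioxo-7-phenylheptanoate F6 and its hemiketal tert-butyl 2-[(6S)-2-hydroxy-4-oxo-6-phenyloxan-2-yl]-5-methylhex-4-enoate F7 to tert-butyl 5-methyl-2-[(2S)-4-oxo-2-phenyl-3,4-dihydro-2H-pyran-6-yl]hex-4-enoate F8. The tert-butyl ester also takes the dianionic Carroll rearrangement out of the dianion step.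
- TBSOTf and 2,6-lutidine (CH2Cl2, 0 °C) would exchange the tert-butyl group for silicon to give tert-butyldimethylsilyl 5-methyl-2-[(2S)-4-oxo-2-phenyl-3,4-dihydro-2H-pyran-6-yl]hex-4-enoate F9.
- (COCl)2 with catalytic DMF would convert F9 under neutral conditions into acid chloride 14, where the route is rejoined inside step 6.

Step 7. The alkene may be over-reduced to the saturated chain, the reaction may stop at the hydroperoxide, or C4=O may be reduced by hydride. The fallback is ionic and sets out from 19.
- HCl (4 M in dioxane, CH2Cl2, 0 °C) would add in the Markovnikov sense to give (2S)-8-(3-chloro-3-methylbutyl)-5-hydroxy-7-methoxy-2-phenylchroman-4-one F10. With O7 methylated, no phenol can trap the cation as a chroman.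
- Silver-assisted hydrolysis (Ag2CO3, acetone/H2O, 20 °C) would then give 20.

**Further compounds**
F1 | step 6 | 5-{5-methyl-2-[(2S)-4-oxo-2-phenyl-3,4-dihydro-2H-pyran-6-yl]hex-4-enoyl}-2,2-dimethyl-1,3-dioxane-4,6-dione | O1[C@H](c2ccccc2)CC(=O)C=C1C(CC=C(C)C)C(=O)C3C(=O)OC(C)(C)OC3=O
F2 | step 6 | methyl 7-methyl-3-oxo-4-[(2S)-4-oxo-2-phenyl-3,4-dihydro-2H-pyran-6-yl]oct-6-enoate | O1[C@H](c2ccccc2)CC(=O)C=C1C(CC=C(C)C)C(=O)CC(=O)OC
F3 | step 6 | methyl 3-methoxy-7-methyl-4-[(2S)-4-oxo-2-phenyl-3,4-dihydro-2H-pyran-6-yl]octa-2,6-dienoate (E/Z mixture) | O1[C@H](c2ccccc2)CC(=O)C=C1C(CC=C(C)C)C(OC)=CC(=O)OC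
F4 | step 4 | tert-butyl acetoacetate | CC(=O)CC(=O)OC(C)(C)C
F5 | step 4 | tert-butyl 2-acetyl-5-methylhex-4-enoate | CC(=O)C(CC=C(C)C)C(=O)OC(C)(C)C
F6 | step 4 | tert-butyl (7S)-7-hydroxy-2-(3-methylbut-2-en-1-yl)-3,5-dioxo-7-phenylheptanoate | O[C@H](c1ccccc1)CC(=O)CC(=O)C(CC=C(C)C)C(=O)OC(C)(C)C
F7 | step 4 | tert-butyl 2-[(6S)-2-hydroxy-4-oxo-6-phenyloxan-2-yl]-5-methylhex-4-enoate | O1[C@H](c2ccccc2)CC(=O)CC1(O)C(CC=C(C)C)C(=O)OC(C)(C)C
F8 | step 4 | tert-butyl 5-methyl-2-[(2S)-4-oxo-2-phenyl-3,4-dihydro-2H-pyran-6-yl]hex-4-enoate | O1[C@H](c2ccccc2)CC(=O)C=C1C(CC=C(C)C)C(=O)OC(C)(C)C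
F9 | step 4 | tert-butyldimethylsilyl 5-methyl-2-[(2S)-4-oxo-2-phenyl-3,4-dihydro-2H-pyran-6-yl]hex-4-enoate | O1[C@H](c2ccccc2)CC(=O)C=C1C(CC=C(C)C)C(=O)O[Si](C)(C)C(C)(C)C
F10 | step 7 | (2S)-8-(3-chloro-3-methylbutyl)-5-hydroxy-7-methoxy-2-phenylchroman-4-one | COc1cc(O)c2c(c1CCC(C)(C)Cl)O[C@H](c1ccccc1)CC2=O
A1 | direct plan | phloroglucinol | Oc1cc(O)cc(O)c1
A2 | direct plan | 5,7-bis(methoxymethoxy)chroman-2-one | O=C1CCc2c(OCOC)cc(OCOC)cc2O1
A3 | direct plan | 2-hydroxy-3-(3-hydroxy-3-methylbutyl)-4,6-bis(methoxymethoxy)benzaldehyde | CC(C)(O)CCc1c(O)c(C=O)c(OCOC)cc1OCOC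
A4 | direct plan | 3-(3-hydroxy-3-methylbutyl)-4,6-bis(methoxymethoxy)-2-(1-phenylvinyloxy)benzaldehyde | C=C(Oc1c(CCC(C)(C)O)c(OCOC)cc(OCOC)c1C=O)c1ccccc1
A5 | direct plan | (2S)-8-(3-hydroxy-3-methylbutyl)-5,7-bis(methoxymethoxy)-2-phenylchroman-4-one | CC(C)(O)CCc1c(OCOC)cc(OCOC)c2c1O[C@H](c1ccccc1)CC2=O
A6 | direct plan | (2S)-5,7-dihydroxy-8-(3-hydroxy-3-methylbutyl)-2-phenylchroman-4-one | CC(C)(O)CCc1c(O)cc(O)c2c1O[C@H](c1ccccc1)CC2=O
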